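**Plan**
1. Retrosynthesis: the docosyl chain (C1′–C22′, counted outward from pyrrole C3) is cut first at the C7′–C8′ CH2–CH2 bond, giving a pentadecyl electrophile and a 2-formylpyrrole that carries a hept-6-enyl chain. The second cut is the C3–C1′ bond between ring and chain.
2. Forward: zinc insertion into 7-bromohept-1-ene (1) gives alkylzinc 2, and Negishi coupling with 3-bromo-1H-pyrrole-2-carbaldehyde (3) gives alkene 4. Finkelstein exchange turns 1-bromopentadecane (5) into iodide 6, and nickel hydride hydroalkylation of 4 with 6 joins the halves and gives target 7 directly. The pyrrole ring is bought intact with formyl at C2 and bromine at C3, so the 2,3-pattern is fixed from the start.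
3. Enabling feature: from C1′ to C22′ the chain is unbranched, saturated and free of heteroatoms, so the C7′–C8′ bond is what forms when H and a primary alkyl add in the anti-Markovnikov sense across a terminal C6′=C7′ vinyl group. The C2 formyl group is conjugated through the ring to N1 (a vinylogous formamide with an N1–H···O=C contact) and is a poor hydride acceptor, so N–H and CHO are carried unprotected and no redox adjustment follows.
4. Stereochemistry: the target has no stereocentre and no stereogenic double bond. The only selectivities are regiochemical (linear addition in the key step; C3 substitution fixed by the bromide).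

Key step: step 4

Assumption: the three starting materials (1, 3, 5) are catalogue chemicals, and alkylzinc 2 is handled as a titrated solution and counted as an isolated intermediate.

Step 1
Reactants: 1 7-bromohept-1-ene
Product: 2 hept-6-en-1-ylzinc bromide (titrated DMA solution)
Conditions: Zn dust (1.5 equiv), I2 (5 mol%), DMA, 80 °C
Reagents that add atoms: zinc, [Zn]
Why: Direct insertion of iodine-activated zinc into a primary alkyl bromide in a polar aprotic solvent (organozinc formation by oxidative insertion) should give the alkylzinc bromide, the remote terminal alkene being inert and too far away for fast radical cyclisation.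

Step 2
Reactants: 2 hept-6-en-1-ylzinc bromide; 3 3-bromo-1H-pyrrole-2-carbaldehyde
Product: 4 3-(hept-6-en-1-yl)-1H-pyrrole-2-carbaldehyde
Conditions: Pd(OAc)2 (2 mol%), SPhos (4 mol%), THF/DMA, 25–40 °C, slow addition of 2 (2.2 equiv); aq. NH4Cl
Reagents that add atoms: none
Why: Negishi coupling of a primary alkylzinc halide with a heteroaryl bromide, whose C3–Br bond is activated for oxidative addition by the adjacent C2 formyl group, should give the 3-alkyl product with ring regiochemistry fixed by the bromide; alkylzinc halides do not add to the deactivated aldehyde, and slow addition of excess 2 limits loss by N–H protonolysis.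

Step 3
Reactants: 5 1-bromopentadecane
Product: 6 1-iodopentadecane
Conditions: NaI (3 equiv), acetone, reflux
Reagents that add atoms: sodium iodide, [Na+].[I-]
Why: Finkelstein halide exchange (SN2 at a primary carbon) should be driven to completion by precipitation of sodium bromide from acetone.

Step 4
Reactants: 4 3-(hept-6-en-1-yl)-1H-pyrrole-2-carbaldehyde; 6 1-iodopentadecane
Product: 7 3-docosyl-1H-pyrrole-2-carbaldehyde
Conditions: NiBr2·diglyme (10 mol%), i-Pr-Pybox (12 mol%), (EtO)2MeSiH (2.5 equiv), Na2CO3 (2 equiv), 6 (1.5 equiv), DMA, 25–30 °C; aq. NH4Cl
Reagents that add atoms: none
Why: A ligated Ni–H, formed from the nickel(II) salt, the hydrosilane and carbonate, inserts into the terminal C6′=C7′ double bond of 4 to place nickel on the primary carbon C7′, while low-valent nickel abstracts iodine from 6 to give the pentadecyl radical, which is captured by the alkylnickel and released by reductive elimination as the C7′–C8′ bond. The closest known reaction type is the nickel hydride catalysed reductive anti-Markovnikov hydroalkylation of unactivated terminal alkenes with primary alkyl iodides and a hydrosilane. No ring is closed and no stereocentre is formed, so no closure mode or stereocontrol element arises. The step needs linear regioselectivity, which the unhindered monosubstituted vinyl group secures because both insertion and C–C bond formation favour the primary alkylnickel, so any chain walking should return to the terminus before coupling. It also needs chemoselectivity for the alkene over the formyl group and N–H, which the substrate supplies because the C2 aldehyde is a vinylogous formamide deactivated by N1 and held in an N–H···O=C hydrogen bond, and because the weak heterogeneous base leaves the pyrrole largely protonated so that N-alkylation by 6 should not compete. The chain is formed at its final oxidation level, so the product is the target with nothing to remove or adjust.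

**Compound list**
1 | 7-bromohept-1-ene | C=CCCCCCBr | starting material
2 | hept-6-en-1-ylzinc bromide | C=CCCCCC[Zn]Br | intermediate
3 | 3-bromo-1H-pyrrole-2-carbaldehyde | O=Cc1[nH]ccc1Br | starting material
4 | 3-(hept-6-en-1-yl)-1H-pyrrole-2-carbaldehyde | C=CCCCCCc1cc[nH]c1C=O | intermediate
5 | 1-bromopentadecane | CCCCCCCCCCCCCCCBr | starting material
6 | 1-iodopentadecane | CCCCCCCCCCCCCCCI | intermediate
7 | 3-docosyl-1H-pyrrole-2-carbaldehyde | CCCCCCCCCCCCCCCCCCCCCCc1cc[nH]c1C=O | target

Total step count: 4. Longest linear sequence: 3 steps (steps 1, 2, 4); step 3 is a one-step side branch.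

**Steps most likely to fail**

1. Step 4. Possible failures: hydride transfer from Ni–H/silane to the formyl group, sequestration of nickel by the N,O-chelating 2-formylpyrrolide, N-alkylation of the pyrrole by the iodide, or hydrodehalogenation and alkene reduction outrunning C–C coupling. Fallback: the same C7′–C8′ bond is made as an alkene by cross-metathesis and then saturated. The fallback sets out from 3. Negishi coupling as in step 2 with oct-7-en-1-ylzinc bromide F1 (from 8-bromooct-1-ene and zinc as in step 1) should give 3-(oct-7-en-1-yl)-1H-pyrrole-2-carbaldehyde F2. Cross-metathesis with excess hexadec-1-ene (second-generation Ru–NHC benzylidene catalyst, CH2Cl2, 40 °C) should give 3-[(7E)-docos-7-en-1-yl]-1H-pyrrole-2-carbaldehyde F3, whose E/Z composition is of no consequence. Hydrogenation (H2, 1 atm, Pd/C, EtOAc, rt), which should leave the pyrrole and its deactivated aldehyde untouched, comes back to the route at 7.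

2. Step 2. Possible failures: protonolysis of the alkylzinc by the pyrrole N–H, slow oxidative addition into the N-zincated electron-rich bromopyrrole, or protodebromination. Fallback: the polarity is reversed, with the pyrrole as nucleophile and the formyl group introduced afterwards. The fallback sets out from 1. Commercial 3-bromo-1-(triisopropylsilyl)pyrrole is treated with t-BuLi (THF, −78 °C) to give 3-lithio-1-(triisopropylsilyl)-1H-pyrrole F4, which is alkylated with 1 to give 3-(hept-6-en-1-yl)-1-(triisopropylsilyl)-1H-pyrrole F5. TBAF (THF, rt) should give 3-(hept-6-en-1-yl)-1H-pyrrole F6. Vilsmeier–Haack formylation (POCl3, DMF, 0 °C; aq. NaOAc), expected to favour the α-position next to the alkyl group, comes back to the route at 4 after chromatographic removal of the 4-alkyl isomer.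

3. Step 1. Possible failures: incomplete insertion into passivated zinc, or Wurtz-type homocoupling at 80 °C. Fallback: magnesium insertion followed by transmetalation. The fallback sets out from 1. Mg turnings in THF should give hept-6-en-1-ylmagnesium bromide F7, and addition to ZnBr2 (1.05 equiv, THF, 0 °C) comes back to the route at 2.

**Further compounds**
F1 | step 4 | oct-7-en-1-ylzinc bromide | C=CCCCCCC[Zn]Br
F2 | step 4 | 3-(oct-7-en-1-yl)-1H-pyrrole-2-carbaldehyde | C=CCCCCCCc1cc[nH]c1C=O
F3 | step 4 | 3-[(7E)-docos-7-en-1-yl]-1H-pyrrole-2-carbaldehyde | CCCCCCCCCCCCCC/C=C/CCCCCCc1cc[nH]c1C=O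
F4 | step 2 | 3-lithio-1-(triisopropylsilyl)-1H-pyrrole | [Li]c1ccn(c1)[Si](C(C)C)(C(C)C)C(C)C
F5 | step 2 | 3-(hept-6-en-1-yl)-1-(triisopropylsilyl)-1H-pyrrole | C=CCCCCCc1ccn(c1)[Si](C(C)C)(C(C)C)C(C)C
F6 | step 2 | 3-(hept-6-en-1-yl)-1H-pyrrole | C=CCCCCCc1cc[nH]c1
F7 | step 1 | hept-6-en-1-ylmagnesium bromide | C=CCCCCC[Mg]Br
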